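**Plan**

- Retrosynthetic cuts: the acetate and C12–Br come off last (Br from the 12R alcohol by SN2 inversion). The oxocene is opened at C8–C9 and C11–C12, leaving an acyclic ether C8–C7–O–C13–C12 (boron on C8, masked aldehyde at C12) and a C9–C10–C11 bridge built on boron in the same pot from CH2Cl2 and vinylMgBr. Further cuts: O–C13 (Williamson), C5–C6 (propargylation), C2–C3 (Sonogashira).
- Enabling feature: in the ring, the C12 carbinol (later C–Br) is homoallylic to the Z C9=C10 bond (C12–C11H2–C10H=C9H–C8H2), the retron of an allylboration. With boron on C9 and the ring tether (C8–C7–O–C13) on that same carbon, C11 must add to C12=O through a six-membered B–O–C12–C11–C10–C9 array that bridges the forming eight-membered O/C7–C13 ring.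
- Forward order: ether C7–O–C13 → C12 acetal and C8 boronate → C6 carbinol and E-enyne chain → oxocene (the only ring, closed in the key step) → bromide, desilylation, acetate.
- Stereochemistry: C7 from (R)-benzyl glycidyl ether; C13 from methyl (S)-2-hydroxybutanoate (inverted in the etherification); C6 by chelation-controlled 1,2-induction from C7; C9 (transient) from (+)-pinanediol, relayed to C12 in the ring closure; C12–Br by inversion; Z alkene from the ring, E alkene from hydrozirconation.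

Key step: step 15

Remark: atoms are numbered as in laurencin (C1 alkyne CH, C6 CH–OAc, ring O/C7–C13, C12 CH–Br, C14–C15 ethyl); the two chiral starting materials and bis[(+)-pinanediolato]diboron are taken as purchasable.

**Route**

Step 1
Reactants: 1 (R)-benzyl glycidyl ether
Product: 2 (S)-1-(benzyloxy)-3-[(4-methoxybenzyl)oxy]propan-2-ol
Conditions: 4-MeOC6H4CH2OH, NaH (0.2 equiv), DMF, 60 °C
Reagents that add atoms: 4-methoxybenzyl alcohol COc1ccc(CO)cc1
Why: base-catalysed SN2 opening of the terminal epoxide at its CH2 carbon (epoxide alcoholysis) leaves the future C7 stereocentre untouched and differentiates the two primary oxygens (Bn on the future C6, PMB on the future C8).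

Step 2
Reactants: 3 methyl (S)-2-hydroxybutanoate
Product: 4 methyl (S)-2-{[(trifluoromethyl)sulfonyl]oxy}butanoate
Conditions: Tf2O, 2,6-lutidine, CH2Cl2, −78 → 0 °C
Reagents that add atoms: trifluoromethanesulfonic anhydride O=S(=O)(OS(=O)(=O)C(F)(F)F)C(F)(F)F
Why: O-sulfonylation of the α-hydroxy ester with retention gives the activated secondary electrophile for the ether synthesis.

Step 3
Reactants: 2 (S)-1-(benzyloxy)-3-[(4-methoxybenzyl)oxy]propan-2-ol; 4 methyl (S)-2-{[(trifluoromethyl)sulfonyl]oxy}butanoate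
Product: 5 methyl (R)-2-({(S)-1-(benzyloxy)-3-[(4-methoxybenzyl)oxy]propan-2-yl}oxy)butanoate
Conditions: NaH, THF, 0 °C; then 4, −40 → 0 °C
Reagents that add atoms: none
Why: Williamson etherification in which the sodium alkoxide displaces the α-triflyloxy ester by SN2 with inversion should set C13 as R and join the two secondary carbons C7 and C13 through oxygen.

Step 4
Reactants: 5 methyl (R)-2-({(S)-1-(benzyloxy)-3-[(4-methoxybenzyl)oxy]propan-2-yl}oxy)butanoate
Product: 6 (R)-2-({(S)-1-(benzyloxy)-3-[(4-methoxybenzyl)oxy]propan-2-yl}oxy)butanal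
Conditions: DIBAL-H, CH2Cl2, −78 °C; Rochelle salt
Reagents that add atoms: none
Why: DIBAL reduction of an α-alkoxy methyl ester stops at the chelated hemiacetal aluminate at −78 °C and should deliver the C12 aldehyde without touching C13.

Step 5
Reactants: 6 (R)-2-({(S)-1-(benzyloxy)-3-[(4-methoxybenzyl)oxy]propan-2-yl}oxy)butanal
Product: 7 (S)-1-(benzyloxy)-2-{[(R)-1,1-dimethoxybutan-2-yl]oxy}-3-[(4-methoxybenzyl)oxy]propane
Conditions: HC(OMe)3, PPTS, MeOH, 20 °C
Reagents that add atoms: trimethyl orthoformate COC(OC)OC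
Why: acid-catalysed acetalisation masks C12 for the organometallic steps; the C8 oxygen is still protected, so no cyclic 1,4-dioxane acetal can form.

Step 6
Reactants: 7 (S)-1-(benzyloxy)-2-{[(R)-1,1-dimethoxybutan-2-yl]oxy}-3-[(4-methoxybenzyl)oxy]propane
Product: 8 (R)-3-(benzyloxy)-2-{[(R)-1,1-dimethoxybutan-2-yl]oxy}propan-1-ol
Conditions: DDQ, CH2Cl2/pH 7 buffer, 0 → 20 °C
Reagents that add atoms: none
Why: oxidative PMB cleavage under neutral conditions frees only the C8 hydroxyl, while the benzyl ether and the dimethyl acetal should survive.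

Step 7
Reactants: 8 (R)-3-(benzyloxy)-2-{[(R)-1,1-dimethoxybutan-2-yl]oxy}propan-1-ol
Product: 9 {[(S)-2-{[(R)-1,1-dimethoxybutan-2-yl]oxy}-3-iodopropoxy]methyl}benzene
Conditions: I2, PPh3, imidazole, CH2Cl2, 0 → 20 °C
Reagents that add atoms: iodine II
Why: Appel-type iodination of the primary alcohol under imidazole buffering, which the acetal tolerates.

Step 8
Reactants: 9 {[(S)-2-{[(R)-1,1-dimethoxybutan-2-yl]oxy}-3-iodopropoxy]methyl}benzene
Product: 10 (+)-pinanediol [(R)-3-(benzyloxy)-2-{[(R)-1,1-dimethoxybutan-2-yl]oxy}propyl]boronate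
Conditions: bis[(+)-pinanediolato]diboron, CuI (10 mol %), PPh3, LiOMe, DMF, 25 °C
Reagents that add atoms: bis[(+)-pinanediolato]diboron B1(B2O[C@@H]3C[C@@H]4C[C@@H](C4(C)C)[C@]3(C)O2)O[C@@H]2C[C@@H]3C[C@@H](C3(C)C)[C@]2(C)O1
Why: copper-catalysed borylation of a primary alkyl iodide with a diboron reagent puts the chiral boronic ester on C8; it is run before any C=C or C≡C is present because the C8 radical involved would cyclise onto unsaturation.

Step 9
Reactants: 10 (+)-pinanediol [(R)-3-(benzyloxy)-2-{[(R)-1,1-dimethoxybutan-2-yl]oxy}propyl]boronate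
Product: 11 (+)-pinanediol [(R)-2-{[(R)-1,1-dimethoxybutan-2-yl]oxy}-3-hydroxypropyl]boronate
Conditions: H2 (1 atm), Pd/C, EtOAc, 20 °C
Reagents that add atoms: none
Why: hydrogenolysis of the benzyl ether frees the C6 hydroxyl; the alkyl pinanediol boronate and the acetal are inert to it.

Step 10
Reactants: 11 (+)-pinanediol [(R)-2-{[(R)-1,1-dimethoxybutan-2-yl]oxy}-3-hydroxypropyl]boronate
Product: 12 (+)-pinanediol [(R)-2-{[(R)-1,1-dimethoxybutan-2-yl]oxy}-3-oxopropyl]boronate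
Conditions: Dess–Martin periodinane, NaHCO3, CH2Cl2, 0 → 20 °C
Reagents that add atoms: none
Why: buffered Dess–Martin oxidation gives the α-alkoxy aldehyde (C6) without epimerising C7; it is used crude.

Step 11
Reactants: 12 (+)-pinanediol [(R)-2-{[(R)-1,1-dimethoxybutan-2-yl]oxy}-3-oxopropyl]boronate
Product: 13 (+)-pinanediol [(2R,3R)-2-{[(R)-1,1-dimethoxybutan-2-yl]oxy}-3-hydroxyhex-5-yn-1-yl]boronate
Conditions: CH2=C=CHSnBu3, MgBr2·OEt2, CH2Cl2, −78 → −40 °C
Reagents that add atoms: tributyl(propa-1,2-dien-1-yl)stannane C=C=C[Sn](CCCC)(CCCC)CCCC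
Why: chelation-controlled SE2′ propargylation: magnesium bridges the aldehyde oxygen and the C7 ether oxygen (Cram chelate) and the allenylstannane attacks from the C7–H face, which should set C6 as R, syn to the C7 oxygen.

Step 12
Reactants: 13 (+)-pinanediol [(2R,3R)-2-{[(R)-1,1-dimethoxybutan-2-yl]oxy}-3-hydroxyhex-5-yn-1-yl]boronate
Product: 14 (+)-pinanediol [(2R,3R)-2-{[(R)-1,1-dimethoxybutan-2-yl]oxy}-3-[(triisopropylsilyl)oxy]hex-5-yn-1-yl]boronate
Conditions: TIPSOTf (1.1 equiv), 2,6-lutidine, CH2Cl2, −78 °C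
Reagents that add atoms: triisopropylsilyl trifluoromethanesulfonate CC(C)[Si](OS(=O)(=O)C(F)(F)F)(C(C)C)C(C)C
Why: silylation of the secondary alcohol at low temperature, where the bulky silyl triflate should not activate the acetal, gives an ether that survives organolithium, Grignard and aqueous acid.

Step 13
Reactants: 14 (+)-pinanediol [(2R,3R)-2-{[(R)-1,1-dimethoxybutan-2-yl]oxy}-3-[(triisopropylsilyl)oxy]hex-5-yn-1-yl]boronate
Product: 16 (+)-pinanediol [(2R,3R,5E)-2-{[(R)-1,1-dimethoxybutan-2-yl]oxy}-6-iodo-3-[(triisopropylsilyl)oxy]hex-5-en-1-yl]boronate, via alkenylzirconocene 15 (not isolated)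
Conditions: Cp2Zr(H)Cl, THF, 20 °C; then I2, 0 °C
Reagents that add atoms: iodine II
Why: hydrozirconation of the terminal alkyne (syn addition, Zr on the terminal carbon) followed by iodinolysis with retention should give the E vinyl iodide (C3=C4).

Step 14
Reactants: 16 (+)-pinanediol [(2R,3R,5E)-2-{[(R)-1,1-dimethoxybutan-2-yl]oxy}-6-iodo-3-[(triisopropylsilyl)oxy]hex-5-en-1-yl]boronate
Product: 17 (+)-pinanediol [(2R,3R,5E)-2-{[(R)-1,1-dimethoxybutan-2-yl]oxy}-3-[(triisopropylsilyl)oxy]-8-(triisopropylsilyl)oct-5-en-7-yn-1-yl]boronate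
Conditions: HC≡C–Si(i-Pr)3, Pd(PPh3)2Cl2 (cat.), CuI (cat.), Et3N, THF, 20 °C
Reagents that add atoms: (triisopropylsilyl)acetylene C#C[Si](C(C)C)(C(C)C)C(C)C
Why: Sonogashira coupling proceeds with retention of the E geometry and completes the protected enyne; the sp3 boronate does not transmetalate under these conditions.

Step 15
Reactants: 17 (+)-pinanediol [(2R,3R,5E)-2-{[(R)-1,1-dimethoxybutan-2-yl]oxy}-3-[(triisopropylsilyl)oxy]-8-(triisopropylsilyl)oct-5-en-7-yn-1-yl]boronate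
Product: 22 (2R,3R,8R)-2-ethyl-8-{(1R,3E)-1-[(triisopropylsilyl)oxy]-6-(triisopropylsilyl)hex-3-en-5-yn-1-yl}-3,4,7,8-tetrahydro-2H-oxocin-3-ol, via α-chloro boronate 18 (not isolated), via allylboronate 19 (not isolated), via aldehyde 20 (not isolated), via borate ester 21 (not isolated)
Conditions: CH2Cl2, n-BuLi, THF, −100 °C; ZnCl2, → 20 °C; CH2=CHMgBr, −78 → 20 °C; 2 M aq HCl, THF (3 mM), 20 °C; NaHCO3, 60 °C
Reagents that add atoms: dichloromethane ClCCl; vinylmagnesium bromide C=C[Mg]Br; water O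
Why: Proposed new method: (dichloromethyl)lithium adds to boron and ZnCl2 triggers the 1,2-shift of C8 onto the new carbon C9 with loss of chloride (Matteson homologation, C9 fixed as S by the (+)-pinanediol ester, 18), vinylmagnesium bromide then displaces the chloride in a second 1,2-shift with inversion to give the (9R) α-substituted allylboronate 19, and aqueous acid frees the C12 aldehyde 20. In 20 the γ-carbon C11 adds to C12=O in a closed six-membered B–O–C12–C11–C10–C9 allylboration while the C9=C10 bond appears; the closest known reactions are the chair-type additions of α-substituted allylboronates to aldehydes and type-I intramolecular carbonyl-ene ring closures, and what is new is that the tether C8–C7–O–C13 sits on the boron-bearing carbon, so the allylboration itself closes the ring. The eight-membered oxocene (O, C7–C13) closes by C11–C12 bond formation with the new alkene endocyclic, through a bridged bicyclo[4.2.2] transition state in which B–O spans C9 and C12. C9 is controlled by the auxiliary and C12 by relay from C9, because boron leaves C9 on the ring face to which it delivers the carbonyl oxygen, so 9R should give the 12R alcohol cis to the C13 ethyl group, while C6, C7 and C13 are not touched. The step needs γ-attack only (a secondary boronic ester shows no 1,3-boron shift and has no α-pathway), Z geometry (enforced by the eight-membered ring, C8 pseudo-axial) and ring closure instead of oligomerisation (3 mM). The excess reagents leave no competing allyl donor, since LiCHCl2 decomposes on warming and vinylMgBr is destroyed by the acid.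

Step 16
Reactants: 22 (2R,3R,8R)-2-ethyl-8-{(1R,3E)-1-[(triisopropylsilyl)oxy]-6-(triisopropylsilyl)hex-3-en-5-yn-1-yl}-3,4,7,8-tetrahydro-2H-oxocin-3-ol
Product: 23 (2R,3S,8R)-3-bromo-2-ethyl-8-{(1R,3E)-1-[(triisopropylsilyl)oxy]-6-(triisopropylsilyl)hex-3-en-5-yn-1-yl}-3,4,7,8-tetrahydro-2H-oxocine
Conditions: CBr4, P(n-Oct)3, toluene, 70 °C
Reagents that add atoms: carbon tetrabromide BrC(Br)(Br)Br
Why: Appel-type bromination of the ring alcohol by SN2 displacement of the oxyphosphonium with inversion should place bromine trans to the C13 ethyl group (12S).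

Step 17
Reactants: 23 (2R,3S,8R)-3-bromo-2-ethyl-8-{(1R,3E)-1-[(triisopropylsilyl)oxy]-6-(triisopropylsilyl)hex-3-en-5-yn-1-yl}-3,4,7,8-tetrahydro-2H-oxocine
Product: 24 (1R,3E)-1-[(2R,7S,8R)-7-bromo-8-ethyl-3,6,7,8-tetrahydro-2H-oxocin-2-yl]hex-3-en-5-yn-1-ol
Conditions: TBAF, AcOH, THF, 0 → 20 °C
Reagents that add atoms: none
Why: fluoride cleaves both the O–Si and the alkynyl C–Si bond; buffering with acetic acid should suppress E2 loss of HBr from the secondary bromide.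

Step 18
Reactants: 24 (1R,3E)-1-[(2R,7S,8R)-7-bromo-8-ethyl-3,6,7,8-tetrahydro-2H-oxocin-2-yl]hex-3-en-5-yn-1-ol
Product: 25 (1R,3E)-1-[(2R,7S,8R)-7-bromo-8-ethyl-3,6,7,8-tetrahydro-2H-oxocin-2-yl]hex-3-en-5-yn-1-yl acetate
Conditions: Ac2O, pyridine, DMAP (cat.), CH2Cl2, 0 → 20 °C
Reagents that add atoms: acetic anhydride CC(=O)OC(C)=O
Why: O-acylation of the C6 alcohol with retention completes the target.

**Compound list**

1 | (R)-benzyl glycidyl ether | c1ccccc1COC[C@H]1CO1 | starting material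
2 | (S)-1-(benzyloxy)-3-[(4-methoxybenzyl)oxy]propan-2-ol | c1ccccc1COC[C@H](O)COCc1ccc(OC)cc1 | intermediate
3 | methyl (S)-2-hydroxybutanoate | CC[C@H](O)C(=O)OC | starting material
4 | methyl (S)-2-{[(trifluoromethyl)sulfonyl]oxy}butanoate | CC[C@H](OS(=O)(=O)C(F)(F)F)C(=O)OC | intermediate
5 | methyl (R)-2-({(S)-1-(benzyloxy)-3-[(4-methoxybenzyl)oxy]propan-2-yl}oxy)butanoate | c1ccccc1COC[C@@H](COCc1ccc(OC)cc1)O[C@H](CC)C(=O)OC | intermediate
6 | (R)-2-({(S)-1-(benzyloxy)-3-[(4-methoxybenzyl)oxy]propan-2-yl}oxy)butanal | c1ccccc1COC[C@@H](COCc1ccc(OC)cc1)O[C@H](CC)C=O | intermediate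
7 | (S)-1-(benzyloxy)-2-{[(R)-1,1-dimethoxybutan-2-yl]oxy}-3-[(4-methoxybenzyl)oxy]propane | c1ccccc1COC[C@@H](COCc1ccc(OC)cc1)O[C@H](CC)C(OC)OC | intermediate
8 | (R)-3-(benzyloxy)-2-{[(R)-1,1-dimethoxybutan-2-yl]oxy}propan-1-ol | c1ccccc1COC[C@@H](CO)O[C@H](CC)C(OC)OC | intermediate
9 | {[(S)-2-{[(R)-1,1-dimethoxybutan-2-yl]oxy}-3-iodopropoxy]methyl}benzene | c1ccccc1COC[C@@H](CI)O[C@H](CC)C(OC)OC | intermediate
10 | (+)-pinanediol [(R)-3-(benzyloxy)-2-{[(R)-1,1-dimethoxybutan-2-yl]oxy}propyl]boronate | c1ccccc1COC[C@@H](CB1O[C@@H]2C[C@@H]3C[C@@H](C3(C)C)[C@]2(C)O1)O[C@H](CC)C(OC)OC | intermediate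
11 | (+)-pinanediol [(R)-2-{[(R)-1,1-dimethoxybutan-2-yl]oxy}-3-hydroxypropyl]boronate | OC[C@@H](CB1O[C@@H]2C[C@@H]3C[C@@H](C3(C)C)[C@]2(C)O1)O[C@H](CC)C(OC)OC | intermediate
12 | (+)-pinanediol [(R)-2-{[(R)-1,1-dimethoxybutan-2-yl]oxy}-3-oxopropyl]boronate | O=C[C@@H](CB1O[C@@H]2C[C@@H]3C[C@@H](C3(C)C)[C@]2(C)O1)O[C@H](CC)C(OC)OC | intermediate
13 | (+)-pinanediol [(2R,3R)-2-{[(R)-1,1-dimethoxybutan-2-yl]oxy}-3-hydroxyhex-5-yn-1-yl]boronate | C#CC[C@@H](O)[C@@H](CB1O[C@@H]2C[C@@H]3C[C@@H](C3(C)C)[C@]2(C)O1)O[C@H](CC)C(OC)OC | intermediate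
14 | (+)-pinanediol [(2R,3R)-2-{[(R)-1,1-dimethoxybutan-2-yl]oxy}-3-[(triisopropylsilyl)oxy]hex-5-yn-1-yl]boronate | C#CC[C@@H](O[Si](C(C)C)(C(C)C)C(C)C)[C@@H](CB1O[C@@H]2C[C@@H]3C[C@@H](C3(C)C)[C@]2(C)O1)O[C@H](CC)C(OC)OC | intermediate
15 | (E)-alkenylzirconocene chloride from 14 (Zr on the terminal carbon) | Cl[Zr](/C=C/C[C@@H](O[Si](C(C)C)(C(C)C)C(C)C)[C@@H](CB1O[C@@H]2C[C@@H]3C[C@@H](C3(C)C)[C@]2(C)O1)O[C@H](CC)C(OC)OC)(C1C=CC=C1)C1C=CC=C1 | intermediate
16 | (+)-pinanediol [(2R,3R,5E)-2-{[(R)-1,1-dimethoxybutan-2-yl]oxy}-6-iodo-3-[(triisopropylsilyl)oxy]hex-5-en-1-yl]boronate | I/C=C/C[C@@H](O[Si](C(C)C)(C(C)C)C(C)C)[C@@H](CB1O[C@@H]2C[C@@H]3C[C@@H](C3(C)C)[C@]2(C)O1)O[C@H](CC)C(OC)OC | intermediate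
17 | (+)-pinanediol [(2R,3R,5E)-2-{[(R)-1,1-dimethoxybutan-2-yl]oxy}-3-[(triisopropylsilyl)oxy]-8-(triisopropylsilyl)oct-5-en-7-yn-1-yl]boronate | CC(C)[Si](C(C)C)(C(C)C)C#C/C=C/C[C@@H](O[Si](C(C)C)(C(C)C)C(C)C)[C@@H](CB1O[C@@H]2C[C@@H]3C[C@@H](C3(C)C)[C@]2(C)O1)O[C@H](CC)C(OC)OC | intermediate
18 | (+)-pinanediol [(1S,3R,4R,6E)-1-chloro-3-{[(R)-1,1-dimethoxybutan-2-yl]oxy}-4-[(triisopropylsilyl)oxy]-9-(triisopropylsilyl)non-6-en-8-yn-1-yl]boronate | CC(C)[Si](C(C)C)(C(C)C)C#C/C=C/C[C@@H](O[Si](C(C)C)(C(C)C)C(C)C)[C@@H](C[C@@H](Cl)B1O[C@@H]2C[C@@H]3C[C@@H](C3(C)C)[C@]2(C)O1)O[C@H](CC)C(OC)OC | intermediate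
19 | (+)-pinanediol [(3R,5R,6R,8E)-5-{[(R)-1,1-dimethoxybutan-2-yl]oxy}-6-[(triisopropylsilyl)oxy]-11-(triisopropylsilyl)undeca-1,8-dien-10-yn-3-yl]boronate | CC(C)[Si](C(C)C)(C(C)C)C#C/C=C/C[C@@H](O[Si](C(C)C)(C(C)C)C(C)C)[C@@H](C[C@H](C=C)B1O[C@@H]2C[C@@H]3C[C@@H](C3(C)C)[C@]2(C)O1)O[C@H](CC)C(OC)OC | intermediate
20 | (+)-pinanediol [(3R,5R,6R,8E)-5-{[(R)-1-oxobutan-2-yl]oxy}-6-[(triisopropylsilyl)oxy]-11-(triisopropylsilyl)undeca-1,8-dien-10-yn-3-yl]boronate | CC(C)[Si](C(C)C)(C(C)C)C#C/C=C/C[C@@H](O[Si](C(C)C)(C(C)C)C(C)C)[C@@H](C[C@H](C=C)B1O[C@@H]2C[C@@H]3C[C@@H](C3(C)C)[C@]2(C)O1)O[C@H](CC)C=O | intermediate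
21 | (+)-pinanediol borate ester of 22 (boron on the C12 oxygen) | CC(C)[Si](C(C)C)(C(C)C)C#C/C=C/C[C@@H](O[Si](C(C)C)(C(C)C)C(C)C)[C@H]1C/C=C\C[C@@H](OB2O[C@@H]3C[C@@H]4C[C@@H](C4(C)C)[C@]3(C)O2)[C@@H](CC)O1 | intermediate
22 | (2R,3R,8R)-2-ethyl-8-{(1R,3E)-1-[(triisopropylsilyl)oxy]-6-(triisopropylsilyl)hex-3-en-5-yn-1-yl}-3,4,7,8-tetrahydro-2H-oxocin-3-ol | CC(C)[Si](C(C)C)(C(C)C)C#C/C=C/C[C@@H](O[Si](C(C)C)(C(C)C)C(C)C)[C@H]1C/C=C\C[C@@H](O)[C@@H](CC)O1 | intermediate
23 | (2R,3S,8R)-3-bromo-2-ethyl-8-{(1R,3E)-1-[(triisopropylsilyl)oxy]-6-(triisopropylsilyl)hex-3-en-5-yn-1-yl}-3,4,7,8-tetrahydro-2H-oxocine | CC(C)[Si](C(C)C)(C(C)C)C#C/C=C/C[C@@H](O[Si](C(C)C)(C(C)C)C(C)C)[C@H]1C/C=C\C[C@H](Br)[C@@H](CC)O1 | intermediate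
24 | (1R,3E)-1-[(2R,7S,8R)-7-bromo-8-ethyl-3,6,7,8-tetrahydro-2H-oxocin-2-yl]hex-3-en-5-yn-1-ol | C#C/C=C/C[C@@H](O)[C@H]1C/C=C\C[C@H](Br)[C@@H](CC)O1 | intermediate
25 | (1R,3E)-1-[(2R,7S,8R)-7-bromo-8-ethyl-3,6,7,8-tetrahydro-2H-oxocin-2-yl]hex-3-en-5-yn-1-yl acetate | C#C/C=C/C[C@@H](OC(C)=O)[C@H]1C/C=C\C[C@H](Br)[C@@H](CC)O1 | target

**Step count**

Total: 18 steps. Longest linear sequence: 17 steps (1, 3–18, from compound 1).

**Steps most likely to fail, with fallbacks**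

1. Step 15. Several processes may defeat it.
   - The bridged transition state may be reached too slowly, so that intermolecular allylboration (oligomers) takes over.
   - The α-chloro boronate may lose configuration at C9 through chloride exchange before the Grignard stage, which would erode the C12 selectivity.
   - The β-alkoxy boronate may eliminate in the ate complex.

   Fallback, from 17 back to 22 by known chemistry:
   - Zweifel olefination of the C8–B bond (vinyllithium, THF, −78 °C; I2; NaOMe) would give (4R,5R,7E)-4-{[(R)-1,1-dimethoxybutan-2-yl]oxy}-5-[(triisopropylsilyl)oxy]-10-(triisopropylsilyl)deca-1,7-dien-9-yne F1.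
   - Aqueous acid would unmask (R)-2-{[(4R,5R,7E)-5-[(triisopropylsilyl)oxy]-10-(triisopropylsilyl)deca-1,7-dien-9-yn-4-yl]oxy}butanal F2.
   - Chelation-controlled allylation (allyltributylstannane, MgBr2·OEt2, CH2Cl2, −78 °C) would give (3R,4R)-3-{[(4R,5R,7E)-5-[(triisopropylsilyl)oxy]-10-(triisopropylsilyl)deca-1,7-dien-9-yn-4-yl]oxy}hept-6-en-4-ol F3.
   - Ring-closing metathesis (second-generation Grubbs catalyst, CH2Cl2, 40 °C, high dilution) would close the ring at C9=C10 and rejoin the route at 22.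

2. Step 11. The bulky secondary alkyl group on the chelating ether oxygen may weaken the chelate and lower the facial selectivity at C6. The Lewis acid may also start β-elimination of the β-alkoxy boronate or open the acetal.
   Fallback, from 12 back to 13 with no new compound: catalyst-controlled propargylation under neutral conditions with allenylboronic acid pinacol ester and a chiral BINOL-derived phosphoric acid (TRIP, the enantiomer that delivers the 6R carbinol; toluene, −20 °C). Stereocontrol then rests on the catalyst, not on the chelate.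

3. Step 3. The alkoxide may act as a base toward the triflate (E2 to methyl crotonate), or excess alkoxide may epimerise the α-alkoxy ester at C13.
   Fallback, from 2 back to 6 by an auxiliary-controlled glycolate alkylation:
   - O-alkylation of 2 with bromoacetic acid (NaH, THF) would give 2-({(S)-1-(benzyloxy)-3-[(4-methoxybenzyl)oxy]propan-2-yl}oxy)acetic acid F4.
   - Mixed-anhydride acylation (PivCl, Et3N; lithiated (S)-4-benzyloxazolidin-2-one) would give (S)-4-benzyl-3-[2-({(S)-1-(benzyloxy)-3-[(4-methoxybenzyl)oxy]propan-2-yl}oxy)acetyl]oxazolidin-2-one F5.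
   - Ethylation of its sodium enolate (NaHMDS, EtOTf, THF, −78 °C) anti to the benzyl group would give (S)-4-benzyl-3-[(R)-2-({(S)-1-(benzyloxy)-3-[(4-methoxybenzyl)oxy]propan-2-yl}oxy)butanoyl]oxazolidin-2-one F6.
   - Reductive removal of the auxiliary (LiBH4, Et2O, MeOH) would give (R)-2-({(S)-1-(benzyloxy)-3-[(4-methoxybenzyl)oxy]propan-2-yl}oxy)butan-1-ol F7.
   - Dess–Martin oxidation would return to 6.

Further compounds
F1 | step 15 | (4R,5R,7E)-4-{[(R)-1,1-dimethoxybutan-2-yl]oxy}-5-[(triisopropylsilyl)oxy]-10-(triisopropylsilyl)deca-1,7-dien-9-yne | CC(C)[Si](C(C)C)(C(C)C)C#C/C=C/C[C@@H](O[Si](C(C)C)(C(C)C)C(C)C)[C@@H](CC=C)O[C@H](CC)C(OC)OC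
F2 | step 15 | (R)-2-{[(4R,5R,7E)-5-[(triisopropylsilyl)oxy]-10-(triisopropylsilyl)deca-1,7-dien-9-yn-4-yl]oxy}butanal | CC(C)[Si](C(C)C)(C(C)C)C#C/C=C/C[C@@H](O[Si](C(C)C)(C(C)C)C(C)C)[C@@H](CC=C)O[C@H](CC)C=O
F3 | step 15 | (3R,4R)-3-{[(4R,5R,7E)-5-[(triisopropylsilyl)oxy]-10-(triisopropylsilyl)deca-1,7-dien-9-yn-4-yl]oxy}hept-6-en-4-ol | CC(C)[Si](C(C)C)(C(C)C)C#C/C=C/C[C@@H](O[Si](C(C)C)(C(C)C)C(C)C)[C@@H](CC=C)O[C@H](CC)[C@H](O)CC=C
F0 | step 11 | none | none
F4 | step 3 | 2-({(S)-1-(benzyloxy)-3-[(4-methoxybenzyl)oxy]propan-2-yl}oxy)acetic acid | c1ccccc1COC[C@@H](COCc1ccc(OC)cc1)OCC(=O)O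
F5 | step 3 | (S)-4-benzyl-3-[2-({(S)-1-(benzyloxy)-3-[(4-methoxybenzyl)oxy]propan-2-yl}oxy)acetyl]oxazolidin-2-one | c1ccccc1COC[C@@H](COCc1ccc(OC)cc1)OCC(=O)N1[C@@H](Cc2ccccc2)COC1=O
F6 | step 3 | (S)-4-benzyl-3-[(R)-2-({(S)-1-(benzyloxy)-3-[(4-methoxybenzyl)oxy]propan-2-yl}oxy)butanoyl]oxazolidin-2-one | c1ccccc1COC[C@@H](COCc1ccc(OC)cc1)O[C@H](CC)C(=O)N1[C@@H](Cc2ccccc2)COC1=O
F7 | step 3 | (R)-2-({(S)-1-(benzyloxy)-3-[(4-methoxybenzyl)oxy]propan-2-yl}oxy)butan-1-ol | c1ccccc1COC[C@@H](COCc1ccc(OC)cc1)O[C@H](CC)CO
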